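**The pitfall.** A flat curve tempts me to call a reaction balanced, so I watch the fraction left instead of the fraction made: the part of the charge not yet in X or D.

| flask | E | remark | time |
|---|---|---|---|
| Friday's | 0.25 mM | run made earlier |  |
| Thursday's | 1 mM | run made earlier |  |
| flask | 0.50 mM |  | 40 min |

| run | time / min | X / % | D / % |
|---|---|---|---|
| Friday's | 3.00 | 25.6 | 38.4 |
| Friday's | 8.00 | 36.8 | 58.9 |
| Friday's | 15.0 | 38.7 | 61.3 |
| Friday's | 25.0 | 38.5 | 61.7 |
| Friday's | 30.0 | 38.9 | 61.5 |
| Thursday's | 3.00 | 25.8 | 38.5 |
| Thursday's | 8.00 | 37.5 | 58.9 |
| Thursday's | 15.0 | 38.4 | 61.9 |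
| Thursday's | 25.0 | 38.8 | 60.8 |
| Thursday's | 30.0 | 38.1 | 61.2 |

(readings scatter by 0.3 percentage points)

- which holds at 40 min: what has brought the reaction to rest, or that it has not come to rest (forward and back rates have come level / all of E has reacted / it is still moving)
- amount of X at 40 min, in percent of the E charged
- amount of D at 40 min, in percent of the E charged

- the earlier runs were read with a standard deviation of 0.3 percentage points
- reactions considered so far: L <-> E; J -> Q; Z <-> L; Q -> X; E <-> Z; X <-> D; E -> J
- the reaction counts as stopped when no species that holds the E changes by six tenths of a point or more over the second half of the time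

**Finishing rate.** Friday's and Thursday's runs read alike, so I average them. The fraction left is 35.9% at 3.00 min and 3.95% at 8.00 min. The charge finishes at 0.214 min⁻¹ over the first span and 0.0638 min⁻¹ over the next, a slowing by 3.35. I take the rate to follow the shrinking fraction left, so both halve every 1.57 min, my finishing half-life.

**Accumulated slowing.** On this half-life, the rate from 8.00 min to 40 min falls by a reckoned factor of 1.35 × 10⁶. In this flask I therefore reckon 0.0198% left at half the time and <0.001% at the end, so my answer for this flask is that all of E has reacted. The last readings give X a share 38.6% of the finished charge, and D 61.4%.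

**The forecast.** It says all of E has reacted, with X 38.6% and D 61.4%: “The route E → J → Q → X is one-way, so E drains completely rather than balancing.”

**The flask.** Its result is that all of E has reacted, with X 38.5%, D 61.5% and E 0%.

    L ⇌ E (k = 0.260 s⁻¹)
    J → Q (k = 0.00740 s⁻¹)
    Z ⇌ L (K = 0.480, k = 0.140 s⁻¹)
    Q → X (k = 0.120 s⁻¹)
    E ⇌ Z (K = 3.00, k = 0.150 s⁻¹)
    X ⇌ D (K = 1.60, k = 0.0980 s⁻¹)
    E → J (k = 0.200 s⁻¹)

**Why it held.** In this flask X rests at 38.5% and not 100% because X turns into D and back, as the run without that step proves. My half-life left 0.0198% of this flask's charge at half the time, and the largest change the flask shows over the second half is 0.018 percentage points. The neighbour with 0.30 mM of E has the same 40 min, so my half-life again leaves <0.001%; computed, it gives X 38.5%, D 61.5% and E 0%.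

The runs come from a simulation for an exercise; scatter was added.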